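**Plan** (chain carbons are numbered C1' at the benzylic carbon to C16')

- Retrosynthetic cuts, in order: the two aryl O–CH3 bonds (the hydroquinone is freed last, through the quinone); C12'–C13' (allylic bromide plus lithiated prenyl sulfone); C10'=C11' together with C9'–O in one flask; the terminal isopropylidene alkene of a farnesyl chain (its inner carbon becomes the C10' aldehyde, the rest leaves as acetone); aryl–C1'.
- Enabling feature: C9' carries the hydroxyl and lies between C8'H2 and the (E)-C10'=C11'(CH3) alkene, which is the imprint of a C10' aldehyde oxygenated at its α-carbon and then olefinated by a methyl-bearing stabilised ylide. The benzene ring is the only ring and no ring is formed.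
- Forward: aryl Grignard plus (2E,6E)-farnesyl bromide supplies C1'–C10' with the 2'E and 6'E alkenes ready-made; the terminal alkene is degraded to the aldehyde; the three-component step adds O at C9', then C11', its methyl and the C12' ester; the ester becomes the bromide, the sulfone adds C13'–C16'; deprotection follows.
- Stereochemistry: the only stereocentre, (R)-C9', is set by L-proline in the aminoxylation and no later step touches its C–O bond; 10'E comes from the stabilised ylide.

Key step: step 7

Remark: in the copper-catalysed N–O cleavage of step 8 the PhN fragment is assumed to leave as azobenzene, the redox-neutral outcome when no external reductant is present.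

**Step 1**
Reactants: 1 4-methoxy-2-methylphenol
Product: 2 2-bromo-4-methoxy-6-methylphenol
Conditions: Br2 (1.0 equiv), CH2Cl2, 0 °C
Reagents that add atoms: bromine, BrBr
Why: Electrophilic aromatic bromination directed by the free hydroxyl group, whose para position is occupied by methoxy and one ortho position by methyl, so bromine should enter the remaining ortho carbon.

**Step 2**
Reactants: 2 2-bromo-4-methoxy-6-methylphenol
Product: 3 1-bromo-2,5-dimethoxy-3-methylbenzene
Conditions: MeI, K2CO3, acetone, reflux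
Reagents that add atoms: iodomethane, CI
Why: Williamson ether synthesis of the phenoxide, giving a hydroquinone dimethyl ether that tolerates every later organometallic, hydride and fluoride reagent.

**Step 3**
Reactants: 3 1-bromo-2,5-dimethoxy-3-methylbenzene, 4 (2E,6E)-farnesyl bromide
Product: 6 1-[(2E,6E)-3,7,11-trimethyldodeca-2,6,10-trienyl]-2,5-dimethoxy-3-methylbenzene, via arylmagnesium bromide 5 (not isolated)
Conditions: Mg, THF, reflux; then 4, CuI (5 mol %), THF, −10 °C → rt
Reagents that add atoms: none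
Why: Grignard formation followed by copper-catalysed allylic substitution at the primary carbon of the allylic bromide (α-attack), which should leave the (2E,6E) geometry of the farnesyl unit unchanged.

**Step 4**
Reactants: 6 1-[(2E,6E)-3,7,11-trimethyldodeca-2,6,10-trienyl]-2,5-dimethoxy-3-methylbenzene
Product: 7 (6E,10E)-3-bromo-12-(2,5-dimethoxy-3-methylphenyl)-2,6,10-trimethyldodeca-6,10-dien-2-ol (racemic)
Conditions: NBS (1.05 equiv), THF/H2O, 0 °C
Reagents that add atoms: N-bromosuccinimide, O=C1CCC(=O)N1Br; water, O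
Why: Terminal-selective bromohydrin formation of an oligoprenyl chain, which coils in aqueous THF and exposes the end alkene, with water opening the bromonium ion at the tertiary carbon and the alkenes reacting faster than the dimethoxyarene at 0 °C; the racemic CHBr centre is destroyed in step 6.

**Step 5**
Reactants: 7 (6E,10E)-3-bromo-12-(2,5-dimethoxy-3-methylphenyl)-2,6,10-trimethyldodeca-6,10-dien-2-ol
Product: 8 3-[(3E,7E)-9-(2,5-dimethoxy-3-methylphenyl)-3,7-dimethylnona-3,7-dienyl]-2,2-dimethyloxirane (racemic)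
Conditions: K2CO3, MeOH, rt
Reagents that add atoms: none
Why: Intramolecular Williamson (SN2) displacement of the secondary bromide by the neighbouring tertiary alkoxide, the standard closure of a bromohydrin to an epoxide.

**Step 6**
Reactants: 8 3-[(3E,7E)-9-(2,5-dimethoxy-3-methylphenyl)-3,7-dimethylnona-3,7-dienyl]-2,2-dimethyloxirane
Product: 10 (4E,8E)-10-(2,5-dimethoxy-3-methylphenyl)-4,8-dimethyldeca-4,8-dienal, via vicinal diol 9 (not isolated)
Conditions: H5IO6, THF/H2O, 0 °C → rt
Reagents that add atoms: none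
Why: Acid-promoted hydration of the trisubstituted epoxide (water enters at the tertiary carbon, so its oxygen leaves with acetone) followed by Malaprade glycol cleavage, a standard shortening of a terminal isopropylidene unit to the aldehyde.

**Step 7**
Reactants: 10 (4E,8E)-10-(2,5-dimethoxy-3-methylphenyl)-4,8-dimethyldeca-4,8-dienal, 11 nitrosobenzene, 12 ethyl 2-(triphenylphosphoranylidene)propanoate
Product: 14 ethyl (2E,4R,6E,10E)-4-(anilinooxy)-12-(2,5-dimethoxy-3-methylphenyl)-2,6,10-trimethyldodeca-2,6,10-trienoate, via (2R)-2-anilinooxy aldehyde 13 (not isolated)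
Conditions: L-proline (20 mol %), DMSO, rt, 11 (0.95 equiv) added over 1 h; then 12 (1.5 equiv), CH2Cl2, 0 °C → rt
Reagents that add atoms: none
Why: L-Proline condenses with the unbranched aldehyde 10 to the (E)-enamine, whose C9' attacks the oxygen of nitrosobenzene while the carboxylic acid protonates the nitroso nitrogen, and hydrolysis releases aldehyde 13 and the catalyst; this is the known proline-catalysed α-aminoxylation of aldehydes run in one flask with a Wittig olefination. The acid-bound nitroso group can reach only the enamine face on the carboxyl side, so the single stereocentre of L-proline should set C9' as (R), the sense established for simple aldehydes, and the priority order O, C10', C8' is the same in 13, 14 and the target. Ylide 12 is added before the labile α-oxy aldehyde can epimerise and forms C10'=C11' through an oxaphosphetane; as a stabilised α-methyl ylide it places the ester carbon C12' trans to C9', giving the (E)-alkene. No ring is closed. The step needs O- over N-attack (secured by the hydrogen bond from the proline acid to nitrogen), enamine reaction ahead of any nitroso ene reaction at the C2' and C6' alkenes (secured by the far higher nucleophilicity of the enamine and the slow addition of 11), and olefination without loss of configuration (secured by the nearly neutral ylide).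

**Step 8**
Reactants: 14 ethyl (2E,4R,6E,10E)-4-(anilinooxy)-12-(2,5-dimethoxy-3-methylphenyl)-2,6,10-trimethyldodeca-2,6,10-trienoate
Product: 15 ethyl (2E,4R,6E,10E)-12-(2,5-dimethoxy-3-methylphenyl)-4-hydroxy-2,6,10-trimethyldodeca-2,6,10-trienoate
Conditions: CuSO4·5H2O (30 mol %), MeOH, 0 °C → rt
Reagents that add atoms: none
Why: Copper-catalysed cleavage of the weak N–O bond of an O-alkyl N-arylhydroxylamine, the usual follow-up to aminoxylation, which leaves the alkenes and the C9'–O bond (and so the configuration) untouched.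

**Step 9**
Reactants: 15 ethyl (2E,4R,6E,10E)-12-(2,5-dimethoxy-3-methylphenyl)-4-hydroxy-2,6,10-trimethyldodeca-2,6,10-trienoate
Product: 16 ethyl (2E,4R,6E,10E)-4-[tert-butyl(dimethyl)silyl]oxy-12-(2,5-dimethoxy-3-methylphenyl)-2,6,10-trimethyldodeca-2,6,10-trienoate
Conditions: TBSCl, imidazole, DMF, rt
Reagents that add atoms: tert-butyldimethylsilyl chloride, CC(C)(C)[Si](C)(C)Cl
Why: Standard silylation of a secondary alcohol, needed so that the primary allylic alcohol made next can be brominated alone.

**Step 10**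
Reactants: 16 ethyl (2E,4R,6E,10E)-4-[tert-butyl(dimethyl)silyl]oxy-12-(2,5-dimethoxy-3-methylphenyl)-2,6,10-trimethyldodeca-2,6,10-trienoate
Product: 17 (2E,4R,6E,10E)-4-[tert-butyl(dimethyl)silyl]oxy-12-(2,5-dimethoxy-3-methylphenyl)-2,6,10-trimethyldodeca-2,6,10-trien-1-ol
Conditions: iBu2AlH (2.3 equiv), CH2Cl2, −78 → −20 °C
Reagents that add atoms: none
Why: 1,2-Reduction of an α,β-unsaturated ester by iBu2AlH to the allylic alcohol, which should proceed without conjugate reduction and without touching the silyl or aryl methyl ethers.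

**Step 11**
Reactants: 17 (2E,4R,6E,10E)-4-[tert-butyl(dimethyl)silyl]oxy-12-(2,5-dimethoxy-3-methylphenyl)-2,6,10-trimethyldodeca-2,6,10-trien-1-ol
Product: 18 [(2E,4R,6E,10E)-1-bromo-12-(2,5-dimethoxy-3-methylphenyl)-2,6,10-trimethyldodeca-2,6,10-trien-4-yl]oxy-tert-butyl-dimethylsilane
Conditions: CBr4, PPh3, CH2Cl2, −20 → 0 °C
Reagents that add atoms: tetrabromomethane, BrC(Br)(Br)Br
Why: Appel reaction, an SN2 displacement at the primary allylic carbon under neutral conditions that should keep the alkene geometry and the silyl ether; the bromide is used at once.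

**Step 12**
Reactants: 18 [(2E,4R,6E,10E)-1-bromo-12-(2,5-dimethoxy-3-methylphenyl)-2,6,10-trimethyldodeca-2,6,10-trien-4-yl]oxy-tert-butyl-dimethylsilane, 19 3-methylbut-2-enyl phenyl sulfone
Product: 21 tert-butyl-{[(2E,6E,9R,10E)-13-(benzenesulfonyl)-1-(2,5-dimethoxy-3-methylphenyl)-3,7,11,15-tetramethylhexadeca-2,6,10,14-tetraen-9-yl]oxy}dimethylsilane (both C13' epimers), via lithiated sulfone 20 (not isolated)
Conditions: 19, n-BuLi, THF, −78 °C; then 18, −78 → −20 °C
Reagents that add atoms: none
Why: Alkylation of an α-sulfonyl allyl anion, which reacts at the sulfone-bearing carbon by SN2 at the primary allylic bromide and so forms C12'–C13' without allylic transposition on either partner.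

**Step 13**
Reactants: 21 tert-butyl-{[(2E,6E,9R,10E)-13-(benzenesulfonyl)-1-(2,5-dimethoxy-3-methylphenyl)-3,7,11,15-tetramethylhexadeca-2,6,10,14-tetraen-9-yl]oxy}dimethylsilane
Product: 22 tert-butyl-{[(2E,6E,9R,10E)-1-(2,5-dimethoxy-3-methylphenyl)-3,7,11,15-tetramethylhexadeca-2,6,10,14-tetraen-9-yl]oxy}dimethylsilane
Conditions: PdCl2(dppp) (5 mol %), LiBHEt3, THF, 0 °C
Reagents that add atoms: none
Why: Palladium-catalysed reductive desulfonylation of an allylic sulfone, in which zerovalent palladium formed in the flask ionises the C13'–S bond to a π-allyl complex and hydride is delivered to the less substituted terminus C13', so the C14'=C15' alkene should stay in place and the temporary C13' centre disappears.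

**Step 14**
Reactants: 22 tert-butyl-{[(2E,6E,9R,10E)-1-(2,5-dimethoxy-3-methylphenyl)-3,7,11,15-tetramethylhexadeca-2,6,10,14-tetraen-9-yl]oxy}dimethylsilane
Product: 23 (2E,6E,9R,10E)-1-(2,5-dimethoxy-3-methylphenyl)-3,7,11,15-tetramethylhexadeca-2,6,10,14-tetraen-9-ol
Conditions: Bu4NF, THF, 0 °C → rt
Reagents that add atoms: none
Why: Fluoride-induced cleavage of the Si–O bond, which does not affect the C9'–O bond, the alkenes or the aryl methyl ethers.

**Step 15**
Reactants: 23 (2E,6E,9R,10E)-1-(2,5-dimethoxy-3-methylphenyl)-3,7,11,15-tetramethylhexadeca-2,6,10,14-tetraen-9-ol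
Product: 24 2-[(2E,6E,9R,10E)-9-hydroxy-3,7,11,15-tetramethylhexadeca-2,6,10,14-tetraenyl]-6-methylcyclohexa-2,5-diene-1,4-dione
Conditions: (NH4)2Ce(NO3)6 (2.5 equiv), MeCN/H2O, 0 °C
Reagents that add atoms: water, O
Why: Oxidative demethylation of a hydroquinone dimethyl ether by tetravalent cerium, in which water attacks the methoxy-bearing carbons of the arene radical cation and methanol is lost, a reaction fast enough at 0 °C that isolated trisubstituted alkenes and the secondary allylic alcohol should survive.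

**Step 16**
Reactants: 24 2-[(2E,6E,9R,10E)-9-hydroxy-3,7,11,15-tetramethylhexadeca-2,6,10,14-tetraenyl]-6-methylcyclohexa-2,5-diene-1,4-dione
Product: 25 2-[(2E,6E,9R,10E)-9-hydroxy-3,7,11,15-tetramethylhexadeca-2,6,10,14-tetraenyl]-6-methylbenzene-1,4-diol
Conditions: Na2S2O4, Et2O/H2O, rt, under argon
Reagents that add atoms: none
Why: Two-electron reduction of the para-quinone by dithionite, a mild final step that affects neither the alkenes nor the allylic alcohol and releases the air-sensitive hydroquinone only at the end.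

**Compound list**

1 | 4-methoxy-2-methylphenol | COc1ccc(O)c(C)c1 | starting material
2 | 2-bromo-4-methoxy-6-methylphenol | COc1cc(C)c(O)c(Br)c1 | intermediate
3 | 1-bromo-2,5-dimethoxy-3-methylbenzene | COc1cc(C)c(OC)c(Br)c1 | intermediate
4 | (2E,6E)-1-bromo-3,7,11-trimethyldodeca-2,6,10-triene ((2E,6E)-farnesyl bromide) | CC(C)=CCC/C(C)=C/CC/C(C)=C/CBr | starting material
5 | (2,5-dimethoxy-3-methylphenyl)magnesium bromide | COc1cc(C)c(OC)c([Mg]Br)c1 | intermediate (not isolated)
6 | 1-[(2E,6E)-3,7,11-trimethyldodeca-2,6,10-trienyl]-2,5-dimethoxy-3-methylbenzene | CC(C)=CCC/C(C)=C/CC/C(C)=C/Cc1cc(OC)cc(C)c1OC | intermediate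
7 | (6E,10E)-3-bromo-12-(2,5-dimethoxy-3-methylphenyl)-2,6,10-trimethyldodeca-6,10-dien-2-ol (racemic) | CC(C)(O)C(Br)CC/C(C)=C/CC/C(C)=C/Cc1cc(OC)cc(C)c1OC | intermediate
8 | 3-[(3E,7E)-9-(2,5-dimethoxy-3-methylphenyl)-3,7-dimethylnona-3,7-dienyl]-2,2-dimethyloxirane (racemic) | CC1(C)OC1CC/C(C)=C/CC/C(C)=C/Cc1cc(OC)cc(C)c1OC | intermediate
9 | (6E,10E)-12-(2,5-dimethoxy-3-methylphenyl)-2,6,10-trimethyldodeca-6,10-diene-2,3-diol (racemic) | CC(C)(O)C(O)CC/C(C)=C/CC/C(C)=C/Cc1cc(OC)cc(C)c1OC | intermediate (not isolated)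
10 | (4E,8E)-10-(2,5-dimethoxy-3-methylphenyl)-4,8-dimethyldeca-4,8-dienal | O=CCC/C(C)=C/CC/C(C)=C/Cc1cc(OC)cc(C)c1OC | intermediate
11 | nitrosobenzene | O=Nc1ccccc1 | starting material
12 | ethyl 2-(triphenylphosphoranylidene)propanoate | CCOC(=O)C(C)=P(c1ccccc1)(c1ccccc1)c1ccccc1 | starting material
13 | (2R,4E,8E)-2-(anilinooxy)-10-(2,5-dimethoxy-3-methylphenyl)-4,8-dimethyldeca-4,8-dienal | O=C[C@H](ONc1ccccc1)C/C(C)=C/CC/C(C)=C/Cc1cc(OC)cc(C)c1OC | intermediate (not isolated)
14 | ethyl (2E,4R,6E,10E)-4-(anilinooxy)-12-(2,5-dimethoxy-3-methylphenyl)-2,6,10-trimethyldodeca-2,6,10-trienoate | CCOC(=O)/C(C)=C/[C@H](ONc1ccccc1)C/C(C)=C/CC/C(C)=C/Cc1cc(OC)cc(C)c1OC | intermediate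
15 | ethyl (2E,4R,6E,10E)-12-(2,5-dimethoxy-3-methylphenyl)-4-hydroxy-2,6,10-trimethyldodeca-2,6,10-trienoate | CCOC(=O)/C(C)=C/[C@H](O)C/C(C)=C/CC/C(C)=C/Cc1cc(OC)cc(C)c1OC | intermediate
16 | ethyl (2E,4R,6E,10E)-4-[tert-butyl(dimethyl)silyl]oxy-12-(2,5-dimethoxy-3-methylphenyl)-2,6,10-trimethyldodeca-2,6,10-trienoate | CCOC(=O)/C(C)=C/[C@H](O[Si](C)(C)C(C)(C)C)C/C(C)=C/CC/C(C)=C/Cc1cc(OC)cc(C)c1OC | intermediate
17 | (2E,4R,6E,10E)-4-[tert-butyl(dimethyl)silyl]oxy-12-(2,5-dimethoxy-3-methylphenyl)-2,6,10-trimethyldodeca-2,6,10-trien-1-ol | OC/C(C)=C/[C@H](O[Si](C)(C)C(C)(C)C)C/C(C)=C/CC/C(C)=C/Cc1cc(OC)cc(C)c1OC | intermediate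
18 | [(2E,4R,6E,10E)-1-bromo-12-(2,5-dimethoxy-3-methylphenyl)-2,6,10-trimethyldodeca-2,6,10-trien-4-yl]oxy-tert-butyl-dimethylsilane | BrC/C(C)=C/[C@H](O[Si](C)(C)C(C)(C)C)C/C(C)=C/CC/C(C)=C/Cc1cc(OC)cc(C)c1OC | intermediate
19 | 3-methylbut-2-enyl phenyl sulfone | CC(C)=CCS(=O)(=O)c1ccccc1 | starting material
20 | [1-(benzenesulfonyl)-3-methylbut-2-enyl]lithium | CC(C)=CC([Li])S(=O)(=O)c1ccccc1 | intermediate (not isolated)
21 | tert-butyl-{[(2E,6E,9R,10E)-13-(benzenesulfonyl)-1-(2,5-dimethoxy-3-methylphenyl)-3,7,11,15-tetramethylhexadeca-2,6,10,14-tetraen-9-yl]oxy}dimethylsilane (both C13' epimers) | CC(C)=CC(S(=O)(=O)c1ccccc1)C/C(C)=C/[C@H](O[Si](C)(C)C(C)(C)C)C/C(C)=C/CC/C(C)=C/Cc1cc(OC)cc(C)c1OC | intermediate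
22 | tert-butyl-{[(2E,6E,9R,10E)-1-(2,5-dimethoxy-3-methylphenyl)-3,7,11,15-tetramethylhexadeca-2,6,10,14-tetraen-9-yl]oxy}dimethylsilane | CC(C)=CCC/C(C)=C/[C@H](O[Si](C)(C)C(C)(C)C)C/C(C)=C/CC/C(C)=C/Cc1cc(OC)cc(C)c1OC | intermediate
23 | (2E,6E,9R,10E)-1-(2,5-dimethoxy-3-methylphenyl)-3,7,11,15-tetramethylhexadeca-2,6,10,14-tetraen-9-ol | CC(C)=CCC/C(C)=C/[C@H](O)C/C(C)=C/CC/C(C)=C/Cc1cc(OC)cc(C)c1OC | intermediate
24 | 2-[(2E,6E,9R,10E)-9-hydroxy-3,7,11,15-tetramethylhexadeca-2,6,10,14-tetraenyl]-6-methylcyclohexa-2,5-diene-1,4-dione | CC(C)=CCC/C(C)=C/[C@H](O)C/C(C)=C/CC/C(C)=C/CC1=CC(=O)C=C(C)C1=O | intermediate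
25 | 2-[(2E,6E,9R,10E)-9-hydroxy-3,7,11,15-tetramethylhexadeca-2,6,10,14-tetraenyl]-6-methylbenzene-1,4-diol | CC(C)=CCC/C(C)=C/[C@H](O)C/C(C)=C/CC/C(C)=C/Cc1cc(O)cc(C)c1O | target

**Step count**

Total steps: 16. Longest linear sequence: 16 steps (1 → 25); compounds 4, 11, 12 and 19 are bought.

**Steps most likely to fail**

Step 7. The α-anilinooxy aldehyde may lose configurational purity or oligomerise before it is olefinated, and nitrosobenzene may be consumed by ene reaction with the chain alkenes or by self-condensation, so that conversion of the aldehyde stalls. The fallback sets out from aldehyde 10 and replaces the nitroso electrophile. Dibenzoyl peroxide under enamine catalysis by (R)-α,α-diphenylprolinol trimethylsilyl ether (THF, hydroquinone as radical scavenger, 0 °C), a known organocatalytic α-benzoyloxylation, should give (2R,4E,8E)-2-(benzoyloxy)-10-(2,5-dimethoxy-3-methylphenyl)-4,8-dimethyldeca-4,8-dienal F1, an isolable and configurationally sturdier aldehyde. The (R)-catalyst is chosen because steric shielding addresses the enamine face opposite to the one reached under hydrogen-bond direction by L-proline; the sense should be confirmed on a model aldehyde first. Wittig reaction of F1 with ylide 12 in CH2Cl2 should give ethyl (2E,4R,6E,10E)-4-(benzoyloxy)-12-(2,5-dimethoxy-3-methylphenyl)-2,6,10-trimethyldodeca-2,6,10-trienoate F2, and ethanolysis of the benzoate (K2CO3, EtOH, 0 °C → rt) comes back to the route at hydroxy ester 15.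

Step 4. Bromonium formation may not discriminate well among the three trisubstituted alkenes, and bromination of the electron-rich ring may drain material. The fallback sets out from aryl bromide 3 and builds C9' and C10' instead of uncovering them, so no alkene has to be told apart from another. Grignard reagent 5 is coupled (CuI cat., THF) with geranyl bromide to give 1-[(2E)-3,7-dimethylocta-2,6-dienyl]-2,5-dimethoxy-3-methylbenzene F3. Allylic oxidation of the terminal (E)-methyl group (SeO2 cat., t-BuOOH, salicylic acid, CH2Cl2; then NaBH4 to return any enal) gives (2E,6E)-8-(2,5-dimethoxy-3-methylphenyl)-2,6-dimethylocta-2,6-dien-1-ol F4. Appel bromination (CBr4, PPh3) gives 1-[(2E,6E)-8-bromo-3,7-dimethylocta-2,6-dienyl]-2,5-dimethoxy-3-methylbenzene F5. Alkylation of the lithium enolate of tert-butyl acetate (LiN(iPr)2, THF, −78 °C → rt) gives tert-butyl (4E,8E)-10-(2,5-dimethoxy-3-methylphenyl)-4,8-dimethyldeca-4,8-dienoate F6, and partial reduction (iBu2AlH, 1.1 equiv, CH2Cl2, −78 °C) comes back to the route at aldehyde 10.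

Step 13. Hydride may be delivered to the tertiary end of the π-allyl palladium intermediate, or the alkene may migrate, giving isomers of the terminal prenyl unit that are hard to separate. The fallback sets out from bromide 18 and bypasses sulfone 21. 3-Methylbut-2-enyl chloride is treated with active barium (from BaI2 and lithium biphenylide, THF) to give (3-methylbut-2-enyl)barium chloride F7. In the known allylbarium cross-coupling with allylic halides at −78 °C, the reagent reacts at its own α-carbon and at the α-carbon of the electrophile with retention of alkene geometry. This comes back to the route directly at silyl ether 22.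

**Further compounds**

F1 | step 7 | (2R,4E,8E)-2-(benzoyloxy)-10-(2,5-dimethoxy-3-methylphenyl)-4,8-dimethyldeca-4,8-dienal | O=C[C@H](OC(=O)c1ccccc1)C/C(C)=C/CC/C(C)=C/Cc1cc(OC)cc(C)c1OC
F2 | step 7 | ethyl (2E,4R,6E,10E)-4-(benzoyloxy)-12-(2,5-dimethoxy-3-methylphenyl)-2,6,10-trimethyldodeca-2,6,10-trienoate | CCOC(=O)/C(C)=C/[C@H](OC(=O)c1ccccc1)C/C(C)=C/CC/C(C)=C/Cc1cc(OC)cc(C)c1OC
F3 | step 4 | 1-[(2E)-3,7-dimethylocta-2,6-dienyl]-2,5-dimethoxy-3-methylbenzene | CC(C)=CCC/C(C)=C/Cc1cc(OC)cc(C)c1OC
F4 | step 4 | (2E,6E)-8-(2,5-dimethoxy-3-methylphenyl)-2,6-dimethylocta-2,6-dien-1-ol | OC/C(C)=C/CC/C(C)=C/Cc1cc(OC)cc(C)c1OC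
F5 | step 4 | 1-[(2E,6E)-8-bromo-3,7-dimethylocta-2,6-dienyl]-2,5-dimethoxy-3-methylbenzene | BrC/C(C)=C/CC/C(C)=C/Cc1cc(OC)cc(C)c1OC
F6 | step 4 | tert-butyl (4E,8E)-10-(2,5-dimethoxy-3-methylphenyl)-4,8-dimethyldeca-4,8-dienoate | CC(C)(C)OC(=O)CC/C(C)=C/CC/C(C)=C/Cc1cc(OC)cc(C)c1OC
F7 | step 13 | (3-methylbut-2-enyl)barium chloride | CC(C)=CC[Ba]Cl
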